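## The problem

Target 16 is the 7-O-geranyl ether of (2R,3R)-fustin. It is a chroman-4-one whose ring C is fused to the resorcinol-type ring A, carries the catechol ring B at C2 and a hydroxyl at C3, with the two substituents trans. The only two stereocentres are adjacent. C2 can control C3, because a reagent attacking the C3=C4 enol avoids the C2 aryl group and the trans (diequatorial) dihydroflavonol is also the more stable isomer; there is no practical way from C3 to C2. The absolute problem is therefore C2, a benzylic carbon bound to the ring oxygen O1. This centre is fragile: a C3 enolate can expel the O1 phenoxide (retro-oxa-Michael opening to a chalcone), and a free 4'-phenoxide can open the C2–O1 bond through a quinone methide. The dihydroflavonol is easily dehydrogenated, the catechol is air-sensitive in base, and the two trisubstituted alkenes of the geranyl chain tolerate neither metal carbenoids, dioxiranes, hydrogenation catalysts nor strong acid. Three phenols must be told apart, since only O7 carries the chain. The enabling feature is that C2 lies between O1 and ring B: in an aryl benzyl ether it is a methylene with two enantiotopic, doubly activated C–H bonds, and its neighbour C3, next to the C4 carbonyl, can be the carbenoid carbon of a diazomethyl ketone, so joining C2 to C3 closes ring C.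

## Retrosynthesis

**Geranyl ether and phenol protection.** The last skeletal bond cut is O7–C1 of the geranyl chain; before that only the two aryl silyl ethers of 15 are removed to reach 16. The chain goes on late because its alkenes would not survive the carbenoid, the dioxirane or a hydrogenolysis. Alkylating after complete deprotection is rejected because three phenols and a base-sensitive C2 would then be exposed together. Precursor 13 has a single free phenol, so the forward reaction only has to distinguish the acidic 7-OH from the secondary C3-OH; a Mitsunobu reaction with geraniol 14 does this without base. This requires a 7-O group orthogonal to the ring B silyl ethers: a benzyl ether, removed from 12 by hydrogenolysis before any alkene is present. Benzyl is also preferred at O7 because a silyl ether para to the ketone would be the most labile of the three in the enolate and amine steps.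

**C3–O bond.** Cutting the C3–O bond of 12 leads to flavanone 9 through its silyl enol ether 10. Oxidising after ring closure lets C2 direct C3, and the thermodynamic preference for trans acts as a safeguard. Carrying the oxygen into the ring-forming step would put a second substituent on the carbenoid carbon and change its reactivity. Precursor 9 has one stereocentre less. The forward sequence must enolise without a free enolate and oxidise with a small electrophilic oxidant that respects the facial bias.

**C2–C3 bond (key disconnection).** Cutting C2–C3 of 9 opens ring C and removes the last stereocentre, giving the achiral diazoketone 8. No other cut of ring C does both at once: a cut at O1–C2 (oxa-Michael) leaves a chalcone whose cyclisation is reversible, and a cut at C2–aryl needs a preformed chromone. The forward reaction is an intramolecular carbenoid insertion into one of two enantiotopic benzylic C–H bonds under a chiral carboxylate of divalent rhodium. It must prefer insertion over attack on the O1 lone pair.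

**Diazo group and aryl benzyl ether.** The diazo carbon of 8 is the methyl carbon of ketone 6, reached by trifluoroacetylation (7) and diazo transfer. This is preferred over building the diazoketone from a carboxylic acid derivative, which would need a hazardous one-carbon diazo reagent. Ketone 6 is cut at the O–CH2 bond into phenol 2 and benzyl alcohol 5; the etherification must be neutral so the silyl ethers survive, hence a Mitsunobu reaction. Phenol 2 comes from 1 by selective benzylation of the non-chelated hydroxyl. Alcohol 5 comes from aldehyde 3 by silylation (4) and reduction.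

## Roads not taken

**Alternative 1: dihydroxylation of an enantioenriched flav-3-ene.** The cut is at C3–O and C4–O. An osmium-catalysed syn-dihydroxylation of the 2H-chromene A1 on the face opposite the C2 aryl group would give the 2,3-trans-3,4-cis diol A2. Selective oxidation of the benzylic C4 hydroxyl would then give the dihydroflavonol.
- Merits: the diastereocontrol is of a very dependable kind, and the substrate is not an enolisable ketone during the oxidation. In this respect it is at least as good as, and probably safer than, the enol ether oxidation of the chosen plan.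
- Weak points: the key step forms no C–C bond and no ring and does not set C2. A1 must be obtained in enantioenriched form by separate chemistry, and 2-aryl-2H-chromenes can racemise through reversible 6π ring opening to an ortho-quinone methide. The diol needs a chemoselective oxidation at C4. The benzyl ethers can only be removed by hydrogenolysis before the geranyl chain is attached, which leaves the phenol differentiation to a fully deprotected stage.
- Comparison: the chosen plan sets the absolute configuration in the ring-forming step from an achiral precursor and has the C4 ketone in place from the start.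

**Alternative 2: ring A built last by Diels–Alder aromatisation.** The cut is at C4a–C5 and C8–C8a. The sulfinyl-activated dihydropyranone A3 would react with Danishefsky's diene A4. Loss of the sulfenic acid, the alcohol and the silyl group would aromatise the adduct to the 7-hydroxychromanone A5.
- Merits: the diene regiochemistry delivers a single free 7-OH beside silylated ring B and O3, so geranylation could follow at once. In protecting-group economy at the end this road is better than the chosen plan, which needs a benzyl ether and a hydrogenolysis for the same differentiation.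
- Weak points: it constructs a benzene ring that can be bought. A3 already holds both stereocentres, so the stereochemical problem is only moved to a pyranone that needs its own enantioselective synthesis and sulfinylation. A3 is a β-alkoxy ketone with an acidic C3–H, prone to epimerisation and ring opening under the thermal cycloaddition and elimination conditions. The dienophile is a poorly reactive vinylogous ester that must form a quaternary centre.
- Comparison: the chosen plan uses two commodity aromatics and creates C2 in the ring-forming step; it accepts one extra protecting-group operation in return.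

**Alternative 3: ortho-quinone methide cycloaddition assembling ring C.** The cut is at O1–C2 and C3–C4. A chiral BINOL-derived phosphoric acid would generate the ortho-quinone methide from salicyl alcohol A6 and mediate its [4+2] cycloaddition with the E-enol acetate A7, giving the trans flavan-3-yl acetate A8.
- Merits: two bonds, ring C and both stereocentres form in one step from two simple halves. This is more convergent than the chosen key step, which sets only C2 and leaves C3 to a later oxidation.
- Weak points: A8 lacks the C4 carbonyl, so a two-stage benzylic oxidation must follow. The methide carbon is unsubstituted, so the catalyst must control two centres remote from its binding site. For the required regiochemistry the aryl group of A7 must override the acetoxy group, which makes A7 a weakly nucleophilic partner. The benzyl ethers again force full deprotection before geranylation.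
- Comparison: the chosen plan delivers the ketone oxidation level directly, uses a reaction class already shown for this ring system, and has an orthogonal group at O7.

Key step: step 6

Remark: the sense of induction of Rh2(PTTL)4 in this insertion cannot be predicted with certainty. The catalyst enantiomer that favours the (2S) product is chosen by trial.

## Route

Step 1
Reactants: 1 2',4'-dihydroxyacetophenone
Product: 2 4'-(benzyloxy)-2'-hydroxyacetophenone
Conditions: BnBr (1.05 equiv), K2CO3, acetone, reflux
Reagents that add atoms: benzyl bromide, BrCc1ccccc1
Why: Williamson etherification; the 2'-hydroxyl is hydrogen-bonded to the ketone and less acidic, so only the 4'-phenoxide should be alkylated.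

Step 2
Reactants: 3 3,4-dihydroxybenzaldehyde
Product: 4 3,4-bis(tert-butyldimethylsilyloxy)benzaldehyde
Conditions: TBSCl (2.4 equiv), imidazole, DMF, rt
Reagents that add atoms: tert-butyldimethylsilyl chloride, CC(C)(C)[Si](C)(C)Cl
Why: Standard imidazole-mediated silylation of both phenols; aryl silyl ethers are inert to carbenoids, dioxirane and hydrogenolysis and are cleaved at the end by fluoride without harm to the geranyl ether.

Step 3
Reactants: 4 3,4-bis(tert-butyldimethylsilyloxy)benzaldehyde
Product: 5 [3,4-bis(tert-butyldimethylsilyloxy)phenyl]methanol
Conditions: NaBH4, THF–MeOH, 0 °C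
Reagents that add atoms: none
Why: Hydride reduction of an aryl aldehyde; low temperature and short contact should protect the silyl ether para to the formyl group from alkoxide.

Step 4
Reactants: 2 4'-(benzyloxy)-2'-hydroxyacetophenone; 5 [3,4-bis(tert-butyldimethylsilyloxy)phenyl]methanol
Product: 6 1-{4-(benzyloxy)-2-[3,4-bis(tert-butyldimethylsilyloxy)benzyloxy]phenyl}ethanone
Conditions: PPh3, DIAD, THF, 0 °C to rt
Reagents that add atoms: none
Why: Mitsunobu etherification of a phenol with a primary benzylic alcohol; it forms the future O1–C2 bond under neutral conditions, so the aryl silyl ethers are not exposed to carbonate or phenoxide at elevated temperature.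

Step 5
Reactants: 6 1-{4-(benzyloxy)-2-[3,4-bis(tert-butyldimethylsilyloxy)benzyloxy]phenyl}ethanone
Product: 8 1-{4-(benzyloxy)-2-[3,4-bis(tert-butyldimethylsilyloxy)benzyloxy]phenyl}-2-diazoethanone, via trifluoroacetyl diketone 7 (not isolated)
Conditions: LiN(SiMe3)2, THF, −78 °C, then CF3CO2CH2CF3; aq. HCl work-up; then MsN3, Et3N, H2O (1 equiv), MeCN, rt
Reagents that add atoms: methanesulfonyl azide, CS(=O)(=O)N=[N+]=[N-]
Why: Detrifluoroacetylative (Regitz-type) diazo transfer; the kinetic lithium enolate of the methyl ketone is trifluoroacetylated to 7, whose activated methylene takes up the diazo group with loss of the trifluoroacetyl unit as its sulfonamide. The methyl group is the only enolisable position and no silyl ether sits on the acyl-bearing ring.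

Step 6
Reactants: 8 1-{4-(benzyloxy)-2-[3,4-bis(tert-butyldimethylsilyloxy)benzyloxy]phenyl}-2-diazoethanone
Product: 9 (2S)-7-(benzyloxy)-2-[3,4-bis(tert-butyldimethylsilyloxy)phenyl]chroman-4-one
Conditions: Rh2(PTTL)4 (1 mol %; dirhodium tetrakis[N-phthaloyl-tert-leucinate], used as whichever enantiomer delivers 9), CH2Cl2, 0 °C, slow addition of 8
Reagents that add atoms: none
Why: The dirhodium carboxylate attacks the diazo carbon, dinitrogen leaves, and an electrophilic rhodium carbenoid forms at the future C3; its empty orbital engages one benzylic C–H bond of the O–CH2–aryl group in a three-centre, hydride-shift-like transition state in which C2–C3 forms as hydrogen moves to C3 and the catalyst is released. The closest known reaction type is the enantioselective intramolecular C–H insertion of ortho-alkoxyaryl diazomethyl ketones at the ether α-carbon under chiral carboxylates of divalent rhodium, which gives 2-substituted chroman-4-ones. Ring C closes by 1,6-C–H insertion through a six-membered cyclic array (C3, C4, C4a, C8a, O1, C2); the usual 1,5 mode is unavailable because the fifth atom is O1. The C2 stereocentre is set by the catalyst alone: the phthalimido tert-leucinate ligands should let the carbenoid reach only one of the two enantiotopic benzylic hydrogens, and 8 has no stereocentre to interfere. Two selectivities are needed: insertion over oxonium ylide formation at O1 (which would end in a [1,2]-benzyl shift to a benzofuranone), and one enantiotopic hydrogen over the other. The substrate helps with the first, since the O1 lone pairs are delocalised into the acyl-substituted ring and are weakly nucleophilic, while the C–H bonds are hydridic because positive charge at C2 is stabilised by O1 and by the para-silyloxy group of ring B. A rhodium carboxylate in place of a copper catalyst, a non-coordinating solvent and slow addition should favour concerted insertion and suppress carbene dimerisation. The remote 7-benzyloxy group and the aryl silyl ethers offer no C–H or π bond within reach of the carbenoid.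

Step 7
Reactants: 9 (2S)-7-(benzyloxy)-2-[3,4-bis(tert-butyldimethylsilyloxy)phenyl]chroman-4-one
Product: 10 (2S)-7-(benzyloxy)-2-[3,4-bis(tert-butyldimethylsilyloxy)phenyl]-4-(trimethylsilyloxy)-2H-chromene
Conditions: TMSOTf, Et3N, CH2Cl2, 0 °C; non-aqueous work-up, used crude
Reagents that add atoms: trimethylsilyl trifluoromethanesulfonate, C[Si](C)(C)OS(=O)(=O)C(F)(F)F
Why: Soft enolisation (O-silylation of the carbonyl, then deprotonation at C3 by the amine); no free enolate is formed, so the retro-oxa-Michael opening that would racemise C2 should not occur, and C3 is the only enolisable position.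

Step 8
Reactants: 10 (2S)-7-(benzyloxy)-2-[3,4-bis(tert-butyldimethylsilyloxy)phenyl]-4-(trimethylsilyloxy)-2H-chromene
Product: 12 (2R,3R)-7-(benzyloxy)-2-[3,4-bis(tert-butyldimethylsilyloxy)phenyl]-3-hydroxychroman-4-one, via silyloxy epoxide 11 (not isolated)
Conditions: dimethyldioxirane (acetone solution, 1.2 equiv), CH2Cl2, −78 to −20 °C; then aq. citric acid, THF, 0 °C
Reagents that add atoms: dimethyldioxirane, CC1(C)OO1
Why: Rubottom oxidation; the dioxirane should epoxidise the electron-rich C3=C4 enol ether on the face opposite the C2 aryl group, and mild acid opens epoxide 11 to the α-hydroxy ketone with the C3–O bond intact, giving the 2,3-trans isomer, which is also the thermodynamic one. The descriptor at C2 changes from S to R only because oxygenated C3 now outranks the aryl group; the spatial arrangement is unchanged.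

Step 9
Reactants: 12 (2R,3R)-7-(benzyloxy)-2-[3,4-bis(tert-butyldimethylsilyloxy)phenyl]-3-hydroxychroman-4-one
Product: 13 (2R,3R)-2-[3,4-bis(tert-butyldimethylsilyloxy)phenyl]-3,7-dihydroxychroman-4-one
Conditions: H2 (1 atm), 10% Pd/C, EtOAc, rt
Reagents that add atoms: none
Why: Hydrogenolysis of the aryl benzyl ether, routine in flavonoid deprotection; the aryl silyl ethers are inert in an aprotic solvent, and the conjugated C4 ketone and the cyclic C2–O1 bond react much more slowly than the O-benzyl group, so the reaction is stopped once 12 is consumed.

Step 10
Reactants: 13 (2R,3R)-2-[3,4-bis(tert-butyldimethylsilyloxy)phenyl]-3,7-dihydroxychroman-4-one; 14 geraniol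
Product: 15 (2R,3R)-2-[3,4-bis(tert-butyldimethylsilyloxy)phenyl]-7-{[(2E)-3,7-dimethylocta-2,6-dien-1-yl]oxy}-3-hydroxychroman-4-one
Conditions: PPh3, DIAD, THF, 0 °C to rt
Reagents that add atoms: none
Why: Mitsunobu etherification; the 7-phenol, para to the C4 carbonyl, is the only acidic hydroxyl and acts as pronucleophile, while the primary allylic alcohol 14 is activated much faster than the hindered secondary C3-OH. SN2 displacement at C1 keeps the E-alkene, and the neutral medium leaves C2, C3 and the silyl ethers untouched.

Step 11
Reactants: 15 (2R,3R)-2-[3,4-bis(tert-butyldimethylsilyloxy)phenyl]-7-{[(2E)-3,7-dimethylocta-2,6-dien-1-yl]oxy}-3-hydroxychroman-4-one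
Product: 16 (2R,3R)-2-(3,4-dihydroxyphenyl)-7-{[(2E)-3,7-dimethylocta-2,6-dien-1-yl]oxy}-3-hydroxychroman-4-one
Conditions: Bu4NF (2.2 equiv), AcOH (2.5 equiv), THF, 0 °C
Reagents that add atoms: none
Why: Fluoride cleavage of the two aryl silyl ethers; the acetic acid buffer keeps the liberated catechol protonated so that C2 is not opened through a quinone methide, and the geranyl ether and the dihydroflavonol are inert to buffered fluoride.

## Compound list

1 | 2',4'-dihydroxyacetophenone | CC(=O)c1ccc(O)cc1O | starting material
2 | 4'-(benzyloxy)-2'-hydroxyacetophenone | CC(=O)c1ccc(OCc2ccccc2)cc1O | intermediate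
3 | 3,4-dihydroxybenzaldehyde | O=Cc1ccc(O)c(O)c1 | starting material
4 | 3,4-bis(tert-butyldimethylsilyloxy)benzaldehyde | O=Cc1ccc(O[Si](C)(C)C(C)(C)C)c(O[Si](C)(C)C(C)(C)C)c1 | intermediate
5 | [3,4-bis(tert-butyldimethylsilyloxy)phenyl]methanol | OCc1ccc(O[Si](C)(C)C(C)(C)C)c(O[Si](C)(C)C(C)(C)C)c1 | intermediate
6 | 1-{4-(benzyloxy)-2-[3,4-bis(tert-butyldimethylsilyloxy)benzyloxy]phenyl}ethanone | CC(=O)c1ccc(OCc2ccccc2)cc1OCc1ccc(O[Si](C)(C)C(C)(C)C)c(O[Si](C)(C)C(C)(C)C)c1 | intermediate
7 | 1-{4-(benzyloxy)-2-[3,4-bis(tert-butyldimethylsilyloxy)benzyloxy]phenyl}-4,4,4-trifluorobutane-1,3-dione | O=C(CC(=O)C(F)(F)F)c1ccc(OCc2ccccc2)cc1OCc1ccc(O[Si](C)(C)C(C)(C)C)c(O[Si](C)(C)C(C)(C)C)c1 | intermediate (not isolated)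
8 | 1-{4-(benzyloxy)-2-[3,4-bis(tert-butyldimethylsilyloxy)benzyloxy]phenyl}-2-diazoethanone | [N-]=[N+]=CC(=O)c1ccc(OCc2ccccc2)cc1OCc1ccc(O[Si](C)(C)C(C)(C)C)c(O[Si](C)(C)C(C)(C)C)c1 | intermediate
9 | (2S)-7-(benzyloxy)-2-[3,4-bis(tert-butyldimethylsilyloxy)phenyl]chroman-4-one | c1ccccc1COc1ccc2c(c1)O[C@H](c1ccc(O[Si](C)(C)C(C)(C)C)c(O[Si](C)(C)C(C)(C)C)c1)CC2=O | intermediate
10 | (2S)-7-(benzyloxy)-2-[3,4-bis(tert-butyldimethylsilyloxy)phenyl]-4-(trimethylsilyloxy)-2H-chromene | c1ccccc1COc1ccc2c(c1)O[C@H](c1ccc(O[Si](C)(C)C(C)(C)C)c(O[Si](C)(C)C(C)(C)C)c1)C=C2O[Si](C)(C)C | intermediate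
11 | (2R,3R,4R)-7-(benzyloxy)-2-[3,4-bis(tert-butyldimethylsilyloxy)phenyl]-3,4-epoxy-4-(trimethylsilyloxy)chromane, oxirane oxygen on the face opposite the C2 aryl group | c1ccccc1COc1ccc2c(c1)O[C@H](c1ccc(O[Si](C)(C)C(C)(C)C)c(O[Si](C)(C)C(C)(C)C)c1)[C@H]3O[C@@]23O[Si](C)(C)C | intermediate (not isolated)
12 | (2R,3R)-7-(benzyloxy)-2-[3,4-bis(tert-butyldimethylsilyloxy)phenyl]-3-hydroxychroman-4-one | c1ccccc1COc1ccc2c(c1)O[C@H](c1ccc(O[Si](C)(C)C(C)(C)C)c(O[Si](C)(C)C(C)(C)C)c1)[C@@H](O)C2=O | intermediate
13 | (2R,3R)-2-[3,4-bis(tert-butyldimethylsilyloxy)phenyl]-3,7-dihydroxychroman-4-one | Oc1ccc2c(c1)O[C@H](c1ccc(O[Si](C)(C)C(C)(C)C)c(O[Si](C)(C)C(C)(C)C)c1)[C@@H](O)C2=O | intermediate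
14 | geraniol, (2E)-3,7-dimethylocta-2,6-dien-1-ol | CC(C)=CCC/C(C)=C/CO | starting material
15 | (2R,3R)-2-[3,4-bis(tert-butyldimethylsilyloxy)phenyl]-7-{[(2E)-3,7-dimethylocta-2,6-dien-1-yl]oxy}-3-hydroxychroman-4-one | CC(C)=CCC/C(C)=C/COc1ccc2c(c1)O[C@H](c1ccc(O[Si](C)(C)C(C)(C)C)c(O[Si](C)(C)C(C)(C)C)c1)[C@@H](O)C2=O | intermediate
16 | (2R,3R)-2-(3,4-dihydroxyphenyl)-7-{[(2E)-3,7-dimethylocta-2,6-dien-1-yl]oxy}-3-hydroxychroman-4-one (7-O-geranylfustin, CNP0508026.1) | CC(C)=CCC/C(C)=C/COc1ccc2c(c1)O[C@H](c1ccc(O)c(O)c1)[C@@H](O)C2=O | target

## Step count and risks

Total: 11 steps. Longest linear sequence: 10 steps (3 → 4 → 5 → 6 → 8 → 9 → 10 → 12 → 13 → 15 → 16); the branch from 1 joins at step 4.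

**Step 6 (key step).** The most likely failure is attack of the carbenoid on the O1 lone pair with a subsequent [1,2]-benzyl shift, in place of C–H insertion. The second is insufficient discrimination of the two benzylic hydrogens by the catalyst. The fallback sets out from 2 and returns at 9, forming C2 as a C–aryl bond with no carbenoid. Condensation of 2 with N,N-dimethylformamide dimethyl acetal would give the enaminone (E)-1-[4-(benzyloxy)-2-hydroxyphenyl]-3-(dimethylamino)prop-2-en-1-one F1, which closes under acid to 7-(benzyloxy)-4H-chromen-4-one F2. Separately, commercial 4-bromocatechol would be silylated to 4-bromo-1,2-bis(tert-butyldimethylsilyloxy)benzene F3. Bromine–lithium exchange with n-BuLi and borylation with B(OiPr)3 would give [3,4-bis(tert-butyldimethylsilyloxy)phenyl]boronic acid F4. Enantioselective conjugate addition of F4 to F2 with Pd(OCOCF3)2 and a chiral pyridine–oxazoline ligand, a known entry to 2-arylchroman-4-ones, would then give 9.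

**Step 8.** The trimethylsilyl enol ether may hydrolyse back to 9 before it is oxidised, or epoxidation may occur partly on the face syn to the aryl group. The fallback sets out from 9 and returns at 12: deprotonation with KN(SiMe3)2 in THF at −78 °C and direct hydroxylation of the potassium enolate with 2-(phenylsulfonyl)-3-phenyloxaziridine. No new compound arises (F0). The low temperature is needed to hold back ring opening of the enolate.

**Step 10.** The betaine may activate the secondary C3 hydroxyl, leading to elimination or O3-alkylation, or the phenoxide may attack in the SN2' sense. The fallback sets out from 13 and returns at 15: Williamson alkylation of the 7-phenoxide with geranyl bromide and one equivalent of K2CO3 in acetone at rt, relying on the large acidity gap between the phenol and the alcohol. No new compound arises (F0).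

**Step 4.** Etherification of the hydrogen-bonded, weakly acidic 2'-phenol may be sluggish, with the activated electron-rich benzyl alcohol alkylating the reduced azodicarboxylate instead. The fallback sets out from 5 and returns at 6: conversion of 5 with CBr4 and PPh3 into 4-(bromomethyl)-1,2-bis(tert-butyldimethylsilyloxy)benzene F5, then alkylation of 2 with F5 using K2CO3 and catalytic Bu4NI in acetone at or slightly above rt.

**Step 11.** If buffering is incomplete, basic fluoride may open the C2–O1 bond once the 4'-phenoxide is unmasked, epimerising C2, and the catechol may oxidise in air. The fallback sets out from 13 and returns at 16, reversing the order of the last two operations. Desilylation of 13 with HF·pyridine in THF, acceptable because no acid-sensitive allylic ether is present yet, would give (2R,3R)-fustin F6. Alkylation of its most acidic 7-hydroxyl with geranyl bromide and one equivalent of K2CO3 in DMF at rt would then give 16.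

## Further compounds

F1 | step 6 | (E)-1-[4-(benzyloxy)-2-hydroxyphenyl]-3-(dimethylamino)prop-2-en-1-one | CN(C)/C=C/C(=O)c1ccc(OCc2ccccc2)cc1O
F2 | step 6 | 7-(benzyloxy)-4H-chromen-4-one | O=c1ccoc2cc(OCc3ccccc3)ccc12
F3 | step 6 | 4-bromo-1,2-bis(tert-butyldimethylsilyloxy)benzene | Brc1ccc(O[Si](C)(C)C(C)(C)C)c(O[Si](C)(C)C(C)(C)C)c1
F4 | step 6 | [3,4-bis(tert-butyldimethylsilyloxy)phenyl]boronic acid | OB(O)c1ccc(O[Si](C)(C)C(C)(C)C)c(O[Si](C)(C)C(C)(C)C)c1
F0 | step 8 | none | none
F0 | step 10 | none | none
F5 | step 4 | 4-(bromomethyl)-1,2-bis(tert-butyldimethylsilyloxy)benzene | BrCc1ccc(O[Si](C)(C)C(C)(C)C)c(O[Si](C)(C)C(C)(C)C)c1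
F6 | step 11 | (2R,3R)-fustin, (2R,3R)-2-(3,4-dihydroxyphenyl)-3,7-dihydroxychroman-4-one | Oc1ccc2c(c1)O[C@H](c1ccc(O)c(O)c1)[C@@H](O)C2=O
A1 | alternative 1 | (2S)-7-(benzyloxy)-2-[3,4-bis(benzyloxy)phenyl]-2H-chromene | c1ccc(COc2ccc3c(c2)O[C@H](c2ccc(OCc4ccccc4)c(OCc4ccccc4)c2)C=C3)cc1
A2 | alternative 1 | (2R,3S,4S)-7-(benzyloxy)-2-[3,4-bis(benzyloxy)phenyl]chromane-3,4-diol | c1ccc(COc2ccc3c(c2)O[C@H](c2ccc(OCc4ccccc4)c(OCc4ccccc4)c2)[C@@H](O)[C@H]3O)cc1
A3 | alternative 2 | (2R,3R)-3-(tert-butyldimethylsilyloxy)-2-[3,4-bis(tert-butyldimethylsilyloxy)phenyl]-5-(phenylsulfinyl)-2,3-dihydro-4H-pyran-4-one (configuration at sulfur not specified) | O=C1C(S(=O)c2ccccc2)=CO[C@H](c2ccc(O[Si](C)(C)C(C)(C)C)c(O[Si](C)(C)C(C)(C)C)c2)[C@H]1O[Si](C)(C)C(C)(C)C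
A4 | alternative 2 | Danishefsky's diene, (E)-1-methoxy-3-(trimethylsilyloxy)buta-1,3-diene | CO/C=C/C(=C)O[Si](C)(C)C
A5 | alternative 2 | (2R,3R)-3-(tert-butyldimethylsilyloxy)-2-[3,4-bis(tert-butyldimethylsilyloxy)phenyl]-7-hydroxychroman-4-one | Oc1ccc2c(c1)O[C@H](c1ccc(O[Si](C)(C)C(C)(C)C)c(O[Si](C)(C)C(C)(C)C)c1)[C@@H](O[Si](C)(C)C(C)(C)C)C2=O
A6 | alternative 3 | 5-(benzyloxy)-2-(hydroxymethyl)phenol | OCc1ccc(OCc2ccccc2)cc1O
A7 | alternative 3 | (E)-2-[3,4-bis(benzyloxy)phenyl]ethenyl acetate | CC(=O)O/C=C/c1ccc(OCc2ccccc2)c(OCc2ccccc2)c1
A8 | alternative 3 | (2R,3S)-7-(benzyloxy)-2-[3,4-bis(benzyloxy)phenyl]chroman-3-yl acetate | c1ccc(COc2ccc3c(c2)O[C@H](c2ccc(OCc4ccccc4)c(OCc4ccccc4)c2)[C@@H](OC(C)=O)C3)cc1
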